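**Strategy.** Everything rests on cutting ring A and ring B of the trans-decalin at C3–C4 and C5–C10 (labdane numbering). On ring A, C18 and H5 are cis at C4/C5 and C10 carries the angular C20 methyl; this is the imprint of an (E)-2-methyl-2-enal (C4=C5) adding to a C10=C1–C2=C3 diene whose tether-bearing terminus is methylated. A single intramolecular Diels–Alder reaction therefore closes both rings and sets C4, C5 and C10 under control of C9. The precursor is an acyclic (E,E)-trienal with the C8 methylene, the C9 and C13 stereocentres and a TBDPS-protected C15 hydroxyl; C9 is installed beforehand by Sharpless epoxidation and alkynylalane opening.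

Key step: step 14

Remarks on the chemistry:
- Labdane numbers (C1–C20) are used only as atom labels; configurations are those of the SMILES strings and CIP descriptors. TBDPS = tert-butyldiphenylsilyl, TBS = tert-butyldimethylsilyl, CSA = camphorsulfonic acid.
- Structure check: the E geometries of C4=C5 and C10=C1 and the centres C9 (R) and C13 (S) of trienal 19 map without conflict onto C4, C5, C9, C10 and C13 of cycloadduct 20 and of the target; (S)-citronellol has the correct sense for C13.
- Design choice 1: C18 enters the cycloaddition as an aldehyde, so that a Lewis acid can promote it at low temperature; an ester would need heat, which erodes endo selectivity and invites a 1,5-hydrogen shift in the diene.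
- Design choice 2: C15 is protected as the TBDPS ether and C5 as a TBS ether, so the C5 oxygen can be released selectively with mild acid and no acetal hydrolysis is needed next to the triene.
- Design choice 3: after the cycloaddition the C8 methylene is hydrated before C1=C2 is hydrogenated, because epoxidation or hydrogenation could not tell the two alkenes apart.

**Route**

Step 1
Reactants: 1 (S)-citronellol
Product: 2 tert-butyl{[(3S)-3,7-dimethyloct-6-en-1-yl]oxy}diphenylsilane
Conditions: TBDPSCl, imidazole, DMF, 0 °C → rt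
Reagents that add atoms: tert-butyl(chloro)diphenylsilane, CC(C)(C)[Si](Cl)(c1ccccc1)c1ccccc1
Why: Standard silylation of a primary alcohol with a silyl chloride and imidazole; the robust TBDPS ether is chosen because it must survive acid, base, hydride and Lewis acid and stay on while the C5 TBS ether is removed in step 10.

Step 2
Reactants: 2 citronellyl TBDPS ether
Product: 3 (4S)-6-[(tert-butyldiphenylsilyl)oxy]-4-methylhexanal
Conditions: O3, CH2Cl2, −78 °C; then PPh3, −78 °C → rt
Reagents that add atoms: ozone, [O-][O+]=O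
Why: Ozonolysis with reductive work-up cleaves the only alkene and leaves the aldehyde carbon that becomes C9; the remote C13 centre is untouched.

Step 3
Reactants: 4 triethyl phosphonoacetate; 5 (3-bromopropoxy)(tert-butyl)dimethylsilane
Product: 6 ethyl 5-[(tert-butyldimethylsilyl)oxy]-2-(diethoxyphosphoryl)pentanoate
Conditions: NaH, DMF, 0 °C; then 5, NaI (cat.), 60 °C
Reagents that add atoms: none
Why: SN2 alkylation of the sodium salt of the phosphonoacetate with a primary bromide is the usual way to an α-substituted Horner–Wadsworth–Emmons reagent and brings in C5–C7 together with C8 and C17.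

Step 4
Reactants: 6 substituted phosphonoacetate; 3 aldehyde
Product: 7 ethyl (2E,6S)-8-[(tert-butyldiphenylsilyl)oxy]-2-{3-[(tert-butyldimethylsilyl)oxy]propyl}-6-methyloct-2-enoate
Conditions: NaH, THF, 0 °C; then 3, 0 °C → rt
Reagents that add atoms: none
Why: Horner–Wadsworth–Emmons olefination of an unbranched aldehyde with an α-alkyl phosphonoacetate should favour the (E)-enoate (ester trans to C11); the minor (Z) isomer, which would end as the C9 epimer, is to be removed by chromatography here or after step 5.

Step 5
Reactants: 7 (E)-enoate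
Product: 8 (2E,6S)-8-[(tert-butyldiphenylsilyl)oxy]-2-{3-[(tert-butyldimethylsilyl)oxy]propyl}-6-methyloct-2-en-1-ol
Conditions: i-Bu2AlH (DIBAL-H), CH2Cl2, −78 → 0 °C; aq. potassium sodium tartrate
Reagents that add atoms: none
Why: 1,2-Reduction of an α,β-unsaturated ester to the allylic alcohol with i-Bu2AlH is routine and leaves both silyl ethers and the alkene geometry intact.

Step 6
Reactants: 8 (E)-allylic alcohol
Product: 9 [(2S,3S)-3-{(3S)-5-[(tert-butyldiphenylsilyl)oxy]-3-methylpentyl}-2-{3-[(tert-butyldimethylsilyl)oxy]propyl}oxiran-2-yl]methanol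
Conditions: Ti(OiPr)4 (cat.), L-(+)-diethyl tartrate (cat.), t-BuOOH, 4 Å molecular sieves, CH2Cl2, −20 °C
Reagents that add atoms: tert-butyl hydroperoxide, CC(C)(C)OO
Why: Sharpless asymmetric epoxidation of an (E)-2,3-dialkyl allylic alcohol, a favourable substrate class: the titanium tartrate complex with L-(+)-diethyl tartrate delivers oxygen to the face that gives the (2S,3S)-epoxide, so C9 and the transient C8 centre are set by the reagent and not by the remote C13.

Step 7
Reactants: 9 epoxy alcohol
Product: 10 (2R,3S,6S)-8-[(tert-butyldiphenylsilyl)oxy]-2-{3-[(tert-butyldimethylsilyl)oxy]propyl}-6-methyl-3-[(trimethylsilyl)ethynyl]octane-1,2-diol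
Conditions: Me3SiC≡CH, n-BuLi, toluene, 0 °C; Et2AlCl, 0 °C; then 9, 0 °C → rt
Reagents that add atoms: diethyl[(trimethylsilyl)ethynyl]aluminium, CC[Al](CC)C#C[Si](C)(C)C (generated from ethynyltrimethylsilane, C#C[Si](C)(C)C)
Why: Opening of a 2,3-epoxy alcohol by an alkynylalane at the carbon remote from the hydroxymethyl group (C9), with the aluminium alkoxide of C17 holding the reagent and the fully substituted C8 closed to SN2 attack; the anti (inversion) opening converts the epoxide carbon into C9 with the configuration of the target.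

Step 8
Reactants: 10 diol
Product: 11 (4R)-4-{3-[(tert-butyldimethylsilyl)oxy]propyl}-4-[(3S,6S)-8-[(tert-butyldiphenylsilyl)oxy]-6-methyl-1-(trimethylsilyl)oct-1-yn-3-yl]-1,3-dioxolane-2-thione
Conditions: 1,1'-thiocarbonyldiimidazole, DMAP (cat.), toluene, 80 °C
Reagents that add atoms: 1,1'-thiocarbonyldiimidazole, S=C(n1ccnc1)n1ccnc1
Why: Formation of the cyclic thionocarbonate of a 1,2-diol is the first half of the Corey–Winter olefination; both C–O bonds stay intact.

Step 9
Reactants: 11 cyclic thionocarbonate
Product: 12 [(3R,6S)-8-[(tert-butyldiphenylsilyl)oxy]-3-{5-[(tert-butyldimethylsilyl)oxy]pent-1-en-2-yl}-6-methyloct-1-yn-1-yl]trimethylsilane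
Conditions: P(OMe)3, 110 °C
Reagents that add atoms: none
Why: Corey–Winter olefination: the phosphite removes sulfur, the resulting carbene loses CO2 and leaves the C8=C17 methylene without any base or carbonyl group next to the doubly activated C9–H, so C9 keeps its configuration.

Step 10
Reactants: 12 silylated 1,4-enyne
Product: 14 (5R,8S)-10-[(tert-butyldiphenylsilyl)oxy]-5-ethynyl-8-methyl-4-methylidenedecan-1-ol, via silylalkynol 13 (not isolated)
Conditions: CSA (cat.), MeOH–CH2Cl2, 0 °C → rt; then K2CO3, rt
Reagents that add atoms: none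
Why: Acid-catalysed methanolysis removes the primary TBS ether while the bulkier TBDPS ether stays, and carbonate in methanol then cleaves the alkynyl C–Si bond in the same flask; both are standard desilylations.

Step 11
Reactants: 14 enynol
Product: 16 (5R,8S)-10-[(tert-butyldiphenylsilyl)oxy]-8-methyl-4-methylidene-5-[(2E)-penta-2,4-dien-2-yl]decan-1-ol, via alkenylalane 15 (not isolated)
Conditions: Me3Al, Cp2ZrCl2 (cat.), CH2Cl2, 0 °C → rt; evaporate; then CH2=CHBr, Pd(PPh3)4 (cat.), ZnCl2 (cat.), THF, rt
Reagents that add atoms: trimethylaluminium, C[Al](C)C; vinyl bromide, C=CBr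
Why: Zirconium-catalysed methylalumination adds methyl and aluminium syn across the terminal alkyne (methyl to C10), and palladium-catalysed coupling of the alkenylalane with vinyl bromide (Negishi coupling) proceeds with retention, so the diene forms with C9 trans to C2; the hydroxyl is carried as its aluminium alkoxide and the 1,1-disubstituted alkene does not carbometalate.

Step 12
Reactants: 16 dienol
Product: 17 (5R,8S)-10-[(tert-butyldiphenylsilyl)oxy]-8-methyl-4-methylidene-5-[(2E)-penta-2,4-dien-2-yl]decanal
Conditions: Dess–Martin periodinane, pyridine, CH2Cl2, 0 °C → rt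
Reagents that add atoms: none
Why: Dess–Martin oxidation of a primary alcohol under buffered, non-basic conditions gives the aldehyde without touching the skipped triene; there is no stereocentre next to the new carbonyl.

Step 13
Reactants: 17 aldehyde; 18 2-(triphenylphosphoranylidene)propanal
Product: 19 (2E,7R,10S)-12-[(tert-butyldiphenylsilyl)oxy]-2,10-dimethyl-6-methylidene-7-[(2E)-penta-2,4-dien-2-yl]dodec-2-enal
Conditions: toluene, 70–80 °C
Reagents that add atoms: none
Why: Wittig olefination with a formyl-stabilised ylide gives the (E)-2-methyl-2-enal with high geometric preference; moderate temperature and prompt use of the product are meant to keep the uncatalysed cycloaddition from starting.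

Step 14
Reactants: 19 (E,E)-trienal
Product: 20 (4S,5S,9R,10S,13S)-15-[(tert-butyldiphenylsilyl)oxy]labda-1,8(17)-dien-18-al
Conditions: Me2AlCl (1.1 equiv), CH2Cl2, −78 → −20 °C; aq. potassium sodium tartrate
Reagents that add atoms: none
Why: Coordination of Me2AlCl to the formyl oxygen lowers the dienophile LUMO, so that the (E)-2-methyl-2-enal C4=C5 adds suprafacially to the s-cis C10=C1–C2=C3 diene in a concerted, asynchronous [4+2] with C5–C10 bonding ahead of C3–C4; the closest known reaction type is the Lewis acid-promoted intramolecular Diels–Alder reaction of (E)-2-methyl-2,7,9-decatrienals to trans-fused octalins, here with the less common feature that the tether-bearing diene terminus also carries a methyl group. Ring A (six-membered) closes by the cycloaddition itself through the C3–C4 and C5–C10 bonds, and ring B (six-membered) closes in the fused mode as the four-atom tether C6–C9, attached at the diene terminus C10, settles into a chair while C5–C10 forms. C4 is fixed by the E geometry of the enal, which keeps C18 and H5 cis on ring A with C19 axial; C5 and C10 are fixed relative to C4 by the formyl-endo transition state, which puts H5 anti to C20 (trans fusion) and relies on the E geometry of C10=C1 from step 11; the absolute sense of all three follows from C9, whose C11 chain sits pseudo-equatorial on the chair-like tether and anti to the forming C5–C10 bond, so the dienophile reaches the diene face opposite C11. The step therefore needs endo over exo selectivity and one diene face: the Lewis acid complex should strengthen the endo preference at low temperature, and the C9 centre together with allylic strain against C20 and the C8 methylene should bias the face. The low temperature also avoids a thermal 1,5-hydrogen shift in the diene and epimerisation of the doubly allylic C9.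

Step 15
Reactants: 20 cycloadduct aldehyde
Product: 21 (4S,5S,9R,10S,13S)-15-[(tert-butyldiphenylsilyl)oxy]labda-1,8(17)-dien-18-ol
Conditions: NaBH4, MeOH, 0 °C
Reagents that add atoms: none
Why: Sodium borohydride reduction of the hindered aldehyde to the primary alcohol; nothing else in the molecule is reducible under these conditions.

Step 16
Reactants: 21 dienol
Product: 22 (4S,5S,8S,9S,10R,13S)-15-[(tert-butyldiphenylsilyl)oxy]labd-1-ene-8,18-diol
Conditions: Co(acac)2 (cat.), PhSiH3, O2 (1 atm), i-PrOH, rt
Reagents that add atoms: dioxygen, O=O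
Why: Mukaiyama hydration: hydrogen-atom transfer from a cobalt hydride to the 1,1-disubstituted C8=C17 alkene gives the tertiary C8 radical much faster than a secondary radical could form from the 1,2-disubstituted C1=C2, and O2 should trap it along the equatorial direction, on the face opposite the axial C20 methyl, giving the equatorial C8 hydroxyl and axial C17 methyl of the target.

Step 17
Reactants: 22 unsaturated diol
Product: 23 (4S,5S,8S,9S,10R,13S)-15-[(tert-butyldiphenylsilyl)oxy]labdane-8,18-diol
Conditions: H2 (1 atm), Pd/C, EtOAc, rt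
Reagents that add atoms: none
Why: Heterogeneous catalytic hydrogenation of the remaining cis-disubstituted ring alkene; no stereocentre is formed, and the step follows the hydration because the exocyclic alkene would otherwise be reduced first.

Step 18
Reactants: 23 diol; 24 3-methylbut-2-enoic acid
Product: 25 (4S,5S,8S,9S,10R,13S)-15-[(tert-butyldiphenylsilyl)oxy]-8-hydroxylabdan-18-yl 3-methylbut-2-enoate
Conditions: DCC, DMAP (cat.), CH2Cl2, 0 °C → rt
Reagents that add atoms: none
Why: Steglich esterification acylates the primary neopentyl-type C18 hydroxyl and leaves the tertiary C8 hydroxyl alone; carbodiimide activation avoids the deconjugation of the senecioyl unit that amine bases can cause with the acid chloride.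

Step 19
Reactants: 25 silyl-protected ester
Product: 26 (4S,5S,8S,9S,10R,13S)-8,15-dihydroxylabdan-18-yl 3-methylbut-2-enoate
Conditions: HF·pyridine, pyridine, THF, 0 °C → rt
Reagents that add atoms: none
Why: Fluoride-mediated cleavage of the silyl ether with buffered HF·pyridine frees the C15 hydroxyl; the conjugated ester and the tertiary alcohol are stable under these conditions.

**Compound list**

1 | (S)-citronellol, (3S)-3,7-dimethyloct-6-en-1-ol | CC(C)=CCC[C@H](C)CCO | starting material
2 | tert-butyl{[(3S)-3,7-dimethyloct-6-en-1-yl]oxy}diphenylsilane | CC(C)=CCC[C@H](C)CCO[Si](c1ccccc1)(c1ccccc1)C(C)(C)C | intermediate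
3 | (4S)-6-[(tert-butyldiphenylsilyl)oxy]-4-methylhexanal | O=CCC[C@H](C)CCO[Si](c1ccccc1)(c1ccccc1)C(C)(C)C | intermediate
4 | triethyl phosphonoacetate | CCOC(=O)CP(=O)(OCC)OCC | starting material
5 | (3-bromopropoxy)(tert-butyl)dimethylsilane | BrCCCO[Si](C)(C)C(C)(C)C | starting material
6 | ethyl 5-[(tert-butyldimethylsilyl)oxy]-2-(diethoxyphosphoryl)pentanoate (racemic at C2) | CCOC(=O)C(CCCO[Si](C)(C)C(C)(C)C)P(=O)(OCC)OCC | intermediate
7 | ethyl (2E,6S)-8-[(tert-butyldiphenylsilyl)oxy]-2-{3-[(tert-butyldimethylsilyl)oxy]propyl}-6-methyloct-2-enoate | CCOC(=O)/C(CCCO[Si](C)(C)C(C)(C)C)=C/CC[C@H](C)CCO[Si](c1ccccc1)(c1ccccc1)C(C)(C)C | intermediate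
8 | (2E,6S)-8-[(tert-butyldiphenylsilyl)oxy]-2-{3-[(tert-butyldimethylsilyl)oxy]propyl}-6-methyloct-2-en-1-ol | OC/C(CCCO[Si](C)(C)C(C)(C)C)=C/CC[C@H](C)CCO[Si](c1ccccc1)(c1ccccc1)C(C)(C)C | intermediate
9 | [(2S,3S)-3-{(3S)-5-[(tert-butyldiphenylsilyl)oxy]-3-methylpentyl}-2-{3-[(tert-butyldimethylsilyl)oxy]propyl}oxiran-2-yl]methanol | OC[C@]1(CCCO[Si](C)(C)C(C)(C)C)O[C@H]1CC[C@H](C)CCO[Si](c1ccccc1)(c1ccccc1)C(C)(C)C | intermediate
10 | (2R,3S,6S)-8-[(tert-butyldiphenylsilyl)oxy]-2-{3-[(tert-butyldimethylsilyl)oxy]propyl}-6-methyl-3-[(trimethylsilyl)ethynyl]octane-1,2-diol | OC[C@@](O)(CCCO[Si](C)(C)C(C)(C)C)[C@H](C#C[Si](C)(C)C)CC[C@H](C)CCO[Si](c1ccccc1)(c1ccccc1)C(C)(C)C | intermediate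
11 | (4R)-4-{3-[(tert-butyldimethylsilyl)oxy]propyl}-4-[(3S,6S)-8-[(tert-butyldiphenylsilyl)oxy]-6-methyl-1-(trimethylsilyl)oct-1-yn-3-yl]-1,3-dioxolane-2-thione | S=C1OC[C@@](CCCO[Si](C)(C)C(C)(C)C)([C@H](C#C[Si](C)(C)C)CC[C@H](C)CCO[Si](c2ccccc2)(c2ccccc2)C(C)(C)C)O1 | intermediate
12 | [(3R,6S)-8-[(tert-butyldiphenylsilyl)oxy]-3-{5-[(tert-butyldimethylsilyl)oxy]pent-1-en-2-yl}-6-methyloct-1-yn-1-yl]trimethylsilane | C=C(CCCO[Si](C)(C)C(C)(C)C)[C@H](C#C[Si](C)(C)C)CC[C@H](C)CCO[Si](c1ccccc1)(c1ccccc1)C(C)(C)C | intermediate
13 | (5R,8S)-10-[(tert-butyldiphenylsilyl)oxy]-8-methyl-4-methylidene-5-[(trimethylsilyl)ethynyl]decan-1-ol | C=C(CCCO)[C@H](C#C[Si](C)(C)C)CC[C@H](C)CCO[Si](c1ccccc1)(c1ccccc1)C(C)(C)C | intermediate (not isolated)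
14 | (5R,8S)-10-[(tert-butyldiphenylsilyl)oxy]-5-ethynyl-8-methyl-4-methylidenedecan-1-ol | C=C(CCCO)[C@H](C#C)CC[C@H](C)CCO[Si](c1ccccc1)(c1ccccc1)C(C)(C)C | intermediate
15 | (E)-alkenyl(dimethyl)alane from syn-methylalumination of 14, C5 oxygen as its dimethylaluminium alkoxide | C=C(CCCO[Al](C)C)[C@H](/C(C)=C/[Al](C)C)CC[C@H](C)CCO[Si](c1ccccc1)(c1ccccc1)C(C)(C)C | intermediate (not isolated)
16 | (5R,8S)-10-[(tert-butyldiphenylsilyl)oxy]-8-methyl-4-methylidene-5-[(2E)-penta-2,4-dien-2-yl]decan-1-ol | C=C(CCCO)[C@H](/C(C)=C/C=C)CC[C@H](C)CCO[Si](c1ccccc1)(c1ccccc1)C(C)(C)C | intermediate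
17 | (5R,8S)-10-[(tert-butyldiphenylsilyl)oxy]-8-methyl-4-methylidene-5-[(2E)-penta-2,4-dien-2-yl]decanal | C=C(CCC=O)[C@H](/C(C)=C/C=C)CC[C@H](C)CCO[Si](c1ccccc1)(c1ccccc1)C(C)(C)C | intermediate
18 | 2-(triphenylphosphoranylidene)propanal | CC(C=O)=P(c1ccccc1)(c1ccccc1)c1ccccc1 | starting material
19 | (2E,7R,10S)-12-[(tert-butyldiphenylsilyl)oxy]-2,10-dimethyl-6-methylidene-7-[(2E)-penta-2,4-dien-2-yl]dodec-2-enal | O=C/C(C)=C/CCC(=C)[C@H](/C(C)=C/C=C)CC[C@H](C)CCO[Si](c1ccccc1)(c1ccccc1)C(C)(C)C | intermediate
20 | (4S,5S,9R,10S,13S)-15-[(tert-butyldiphenylsilyl)oxy]labda-1,8(17)-dien-18-al (trans-fused octalin) | O=C[C@@]1(C)CC=C[C@]2(C)[C@@H]1CCC(=C)[C@H]2CC[C@H](C)CCO[Si](c1ccccc1)(c1ccccc1)C(C)(C)C | intermediate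
21 | (4S,5S,9R,10S,13S)-15-[(tert-butyldiphenylsilyl)oxy]labda-1,8(17)-dien-18-ol | OC[C@@]1(C)CC=C[C@]2(C)[C@@H]1CCC(=C)[C@H]2CC[C@H](C)CCO[Si](c1ccccc1)(c1ccccc1)C(C)(C)C | intermediate
22 | (4S,5S,8S,9S,10R,13S)-15-[(tert-butyldiphenylsilyl)oxy]labd-1-ene-8,18-diol | OC[C@@]1(C)CC=C[C@]2(C)[C@@H]1CC[C@](C)(O)[C@H]2CC[C@H](C)CCO[Si](c1ccccc1)(c1ccccc1)C(C)(C)C | intermediate
23 | (4S,5S,8S,9S,10R,13S)-15-[(tert-butyldiphenylsilyl)oxy]labdane-8,18-diol | OC[C@@]1(C)CCC[C@]2(C)[C@@H]1CC[C@](C)(O)[C@H]2CC[C@H](C)CCO[Si](c1ccccc1)(c1ccccc1)C(C)(C)C | intermediate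
24 | 3-methylbut-2-enoic acid (senecioic acid) | CC(C)=CC(=O)O | starting material
25 | (4S,5S,8S,9S,10R,13S)-15-[(tert-butyldiphenylsilyl)oxy]-8-hydroxylabdan-18-yl 3-methylbut-2-enoate | CC(C)=CC(=O)OC[C@@]1(C)CCC[C@]2(C)[C@@H]1CC[C@](C)(O)[C@H]2CC[C@H](C)CCO[Si](c1ccccc1)(c1ccccc1)C(C)(C)C | intermediate
26 | (4S,5S,8S,9S,10R,13S)-8,15-dihydroxylabdan-18-yl 3-methylbut-2-enoate (CNP0280238.1) | CC(C)=CC(=O)OC[C@@]1(C)CCC[C@]2(C)[C@@H]1CC[C@](C)(O)[C@H]2CC[C@H](C)CCO | target

**Step count and risk**

Total step count: 19. Longest linear sequence: 18 steps (steps 1, 2 and 4–19, from 1 to 26); step 3 is a one-step branch.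

The three steps most likely to fail:

Step 14, the cycloaddition. The methyl on the diene terminus disfavours the s-cis conformer, so the reaction may be slow. The Lewis acid may instead trigger cationic ene or Prins-type reactions or isomerisation of the C8 methylene. Endo selectivity or diene-face selectivity may be poor. The fallback removes the Lewis acid and changes the dienophile. It sets out from aldehyde 17, which is condensed with methyl 2-(triphenylphosphoranylidene)propanoate (CH2Cl2, rt) to the methyl trienoate F1. F1 is cyclised without catalyst (toluene, BHT, sealed tube, 170–180 °C) to the methyl ester cycloadduct F2. F2 is reduced with i-Bu2AlH (CH2Cl2, −78 → 0 °C) and the fallback comes back to the route at alcohol 21.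

Step 7, the epoxide opening that sets C9. Ionisation at the fully substituted C8 with attack or a 1,2-shift there, or slow substitution at C9 next to the quaternary carbon, would erode regiochemistry. The fallback replaces substrate-controlled opening by catalyst-controlled allylic substitution. It sets out from allylic alcohol 8, which is converted with diethyl chlorophosphate (pyridine, DMAP) into the allylic diethyl phosphate F3. F3 undergoes copper-catalysed enantioselective SN2′ alkynylation with (i-Bu)2Al–C≡C–SiMe3 (CuCl2·2H2O and a chiral sulfonate-bearing N-heterocyclic carbene ligand, THF, −30 °C). This comes back to the route at enyne 12 and bypasses steps 6–9.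

Step 16, the hydration at C8. Trapping of the planar C8 radical may show poor facial selectivity, or hydrogen-atom transfer may also reach C1=C2. The fallback changes from a radical to an ionic Markovnikov hydration: oxymercuration–demercuration (Hg(OAc)2, THF–H2O, rt; then NaBH4, aq. NaOH). It sets out from 21 and comes back at 22, where water attacks the mercurinium ion at C8 away from the axial C20 methyl; it makes no new compound (F0).

**Further compounds**

F1 | step 14 | methyl (2E,7R,10S)-12-[(tert-butyldiphenylsilyl)oxy]-2,10-dimethyl-6-methylidene-7-[(2E)-penta-2,4-dien-2-yl]dodec-2-enoate | COC(=O)/C(C)=C/CCC(=C)[C@H](/C(C)=C/C=C)CC[C@H](C)CCO[Si](c1ccccc1)(c1ccccc1)C(C)(C)C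
F2 | step 14 | methyl (4S,5S,9R,10S,13S)-15-[(tert-butyldiphenylsilyl)oxy]labda-1,8(17)-dien-18-oate | COC(=O)[C@@]1(C)CC=C[C@]2(C)[C@@H]1CCC(=C)[C@H]2CC[C@H](C)CCO[Si](c1ccccc1)(c1ccccc1)C(C)(C)C
F3 | step 7 | (2E,6S)-8-[(tert-butyldiphenylsilyl)oxy]-2-{3-[(tert-butyldimethylsilyl)oxy]propyl}-6-methyloct-2-en-1-yl diethyl phosphate | CCOP(=O)(OCC)OC/C(CCCO[Si](C)(C)C(C)(C)C)=C/CC[C@H](C)CCO[Si](c1ccccc1)(c1ccccc1)C(C)(C)C
F0 | step 16 | none | none
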